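**Strategy**

Numbering: ring C1 (tertiary carbinol), C5 (angelate), C6 (lactone O–CH), C7, C8 (CHOH), C9 (CH2), C10 (CHCH3). This cycloheptane is cut at C5–C6 and C9–C10 into the oxygenated three-carbon unit C5–C1–C10 and the four-carbon unit C6–C9. One (4+3) cycloaddition of a chiral 1-alkoxy-2-siloxyallyl cation to 3-methoxyfuran forms both bonds, the ring and the C5 and C6 stereocentres. It exploits the 1,4-relation of the C6 lactone oxygen and the C9 methylene plus the C8 oxygen: the furan oxygen becomes the lactone oxygen and is later cut reductively from C9; the methoxy carbon becomes C8, the cation carbonyl C1. The precursor is an acyclic silyl enol ether of a mixed pyruvaldehyde acetal.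

Key step: step 3

Remark on numbering: the other target atoms are C2 (ketone carbon), C3=C4 and C15 in the side chain on C1; C11, C12 (lactone carbonyl) and C13 (exocyclic methylene); C14 is the methyl group on C10. The same numbers are used for all intermediates.

Assumption: the (S)-1-phenylethoxy group is taken to shield the face of cation 6 that would lead to the enantiomeric bicycle; if the sense of induction were the opposite, (R)-1-phenylethanol would be used with no other change.

**Route**

Step 1
Reactants: 1 1,1-dimethoxypropan-2-one; 2 (S)-1-phenylethanol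
Product: 3 1-methoxy-1-[(1S)-1-phenylethoxy]propan-2-one (both epimers at the acetal carbon)
Conditions: p-TsOH (cat.), cyclohexane, 5 Å molecular sieves, 60 °C, excess of 1
Reagents that add atoms: none
Why: Acid-catalysed transacetalization exchanges one methoxy group for the chiral alkoxy group, and the configuration of the acetal carbon is of no consequence because that carbon is ionised in step 3.

Step 2
Reactants: 3 mixed acetal
Product: 4 triethyl({3-methoxy-3-[(1S)-1-phenylethoxy]prop-1-en-2-yl}oxy)silane
Conditions: LiN(i-Pr)2, Et3SiCl, THF, −78 °C (internal quench)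
Reagents that add atoms: chlorotriethylsilane CC[Si](Cl)(CC)CC
Why: Kinetic deprotonation of the methyl group of the methyl ketone and O-silylation (silyl enol ether formation) should give the terminal enol ether; no stereocentre is set.

Step 3
Reactants: 4 silyl enol ether; 5 3-methoxyfuran
Product: 7 (1R,2S,5R)-6-methoxy-2-[(1S)-1-phenylethoxy]-8-oxabicyclo[3.2.1]oct-6-en-3-one (alkoxy group equatorial; anti to the oxygen bridge), via siloxyallyl cation 6 (not isolated)
Conditions: Me3SiOTf (0.1 equiv), CH2Cl2, −95 °C; then Et3N
Reagents that add atoms: none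
Why: Me3SiOTf ionises the mixed acetal with loss of the smaller methoxy group to the W-shaped 1-alkoxy-2-siloxyallyl cation 6, a three-carbon 2π unit (C5–C1–C10) that adds across the 2,5-positions of the furan 4π unit (C9=C8–C7=C6), after which silyl transfer to triflate releases the ketone and the catalyst; the closest known reaction type is the low-temperature (4+3) cycloaddition of alkoxy-substituted siloxyallyl cations carrying a 1-phenylethyl auxiliary with furan. The cycloheptenone ring and the oxygen-bridged pyranone ring are closed together by this intermolecular (4+3) annulation, suprafacial on both partners through a compact transition state, bond C9–C10 being formed ahead of bond C5–C6 (attack of the furan on the cation, then seven-membered ring closure of the enol ether onto the furan-derived oxocarbenium ion). The bridgehead centres C6 and C9 are fixed cis by suprafacial addition to the planar furan, and the C5 alkoxy group should end equatorial because of the W geometry of the cation in the compact transition state, which is also the thermodynamically preferred epimer of the α-alkoxy ketone. The absolute configuration is controlled by the (S)-1-phenylethyl group, whose phenyl ring covers one face of the cation so that the furan adds to the other. The step needs regioselectivity (C10 to the furan carbon next to the methoxy group, C5 to the remote one), secured because the methoxy donor makes furan C2 the most nucleophilic position and the unsubstituted terminus C10 of the alkoxy-stabilised cation the most electrophilic one, and it needs cycloaddition to win over substitution, which the low temperature and the catalytic amount of acid favour.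

Step 4
Reactants: 7 cycloadduct
Product: 9 (1R,2S,4S,5R)-6-methoxy-4-methyl-2-[(1S)-1-phenylethoxy]-8-oxabicyclo[3.2.1]oct-6-en-3-one (C10 methyl axial; syn to the oxygen bridge), via lithium enolate 8 (not isolated)
Conditions: LiN(i-Pr)2, THF, −78 °C; then MeI, DMPU, −78 → −40 °C
Reagents that add atoms: iodomethane CI
Why: Kinetic enolate alkylation, in which deprotonation should occur at C10 (the alkoxy-bearing C5–H is kinetically less acidic) and iodomethane should attack the bicyclic enolate from the exo face syn to the oxygen bridge (axial attack, the endo face being covered by the two-carbon bridge), which sets the C10 methyl axial as required.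

Step 5
Reactants: 9 methylated ketone
Product: 11 4-methyl-3-methylidene-2-[(1S)-1-phenylethoxy]-8-oxabicyclo[3.2.1]octan-6-one (C1 methylene; C8 ketone; ring stereocentres as in 9), via β-hydroxysilane 10 (not isolated)
Conditions: Me3SiCH2Li, CeCl3, THF, −78 → 0 °C; then 1 M aq. HCl, THF, rt
Reagents that add atoms: (trimethylsilyl)methyllithium [Li]C[Si](C)(C)C; water O
Why: Peterson olefination through the weakly basic organocerium reagent should methylenate the hindered C1 ketone without enolisation or epimerisation at C10, and the acidic elimination stage also hydrolyses the methyl enol ether to the C8 ketone; no stereocentre is set.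

Step 6
Reactants: 11 methylene ketone
Product: 12 3-hydroxy-3-(hydroxymethyl)-4-methyl-2-[(1S)-1-phenylethoxy]-8-oxabicyclo[3.2.1]octan-6-one (C1 hydroxyl equatorial and syn to the oxygen bridge; CH2OH axial)
Conditions: OsO4 (cat.), N-methylmorpholine N-oxide, acetone–H2O, rt
Reagents that add atoms: N-methylmorpholine N-oxide C[N+]1([O-])CCOCC1; water O
Why: Upjohn dihydroxylation, in which OsO4 can reach the exocyclic alkene only from the exo face because the endo face lies directly over the two-carbon bridge, so the new C1 oxygen should be placed syn to the oxygen bridge and C2 axial, as in the target.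

Step 7
Reactants: 12 diol
Product: 13 acetonide of 12 (spiro 2,2-dimethyl-1,3-dioxolane on C1)
Conditions: 2,2-dimethoxypropane, PPTS (cat.), CH2Cl2, rt
Reagents that add atoms: 2,2-dimethoxypropane COC(C)(C)OC
Why: Ketalisation of the 1,2-diol protects both hydroxyls for the enolate, reduction and lactone chemistry that follows (any internal hemiketal between the axial CH2OH and the C8 ketone is in equilibrium with the open diol and is drained); no stereocentre is affected.

Step 8
Reactants: 13 acetonide; 14 ethyl glyoxylate
Product: 18 ethyl (E)-2-(bicyclic 8-oxo-7-ylidene)acetate (13 with C7=C11H–CO2Et), via lithium enolate 15 (not isolated), via lithium aldolate 16 (not isolated), via β-mesyloxy ketone 17 (not isolated)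
Conditions: LiN(SiMe3)2, THF, −78 °C; 14; then MeSO2Cl, Et3N, −78 → 0 °C
Reagents that add atoms: none
Why: Aldol condensation, in which the C8 ketone can enolise only towards C7 because C9 is a bridgehead, the enolate should not expel the bridging oxygen at −78 °C (the C6–O bond lies near its nodal plane), and mesylation–elimination of the aldolate should give the conjugated alkylidene that carries C11 and C12.

Step 9
Reactants: 18 alkylidene keto ester
Product: 19 keto ester with the CH2CO2Et group on C7 endo (anti to the oxygen bridge)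
Conditions: H2 (1 atm), Pd/C, pyridine (0.5 equiv), EtOAc, rt
Reagents that add atoms: none
Why: Heterogeneous hydrogenation should deliver hydrogen to C7 from the open exo face, which sets C7 with its side chain endo (the pyran ring can relax to a boat to make room for it), while pyridine suppresses hydrogenolysis of the benzylic ether.

Step 10
Reactants: 19 bicyclic keto ester
Product: 21 trans-fused keto lactone (12,6-olide; C8 ketone; C9 methylene), via hydroxy keto ester 20 (not isolated)
Conditions: SmI2 (2.5 equiv), THF–MeOH, −78 °C; then PPTS (cat.), CH2Cl2, rt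
Reagents that add atoms: none
Why: Reductive cleavage of the α-alkoxy ketone by samarium diiodide (ketyl formation, then β-elimination of the C9–O bond) should turn C9 into a methylene group and free the C6 oxygen with retention, which lactonises onto the ester on the opposite face to give the trans-fused γ-lactone; the C1 ketal and the C5 ether are not α to the ketone and should stay.

Step 11
Reactants: 21 keto lactone
Product: 23 8-O-tert-butyldimethylsilyl ether of the 8β-alcohol, via C8 alcohol 22 (not isolated)
Conditions: LiBH(s-Bu)3, THF, −78 °C; then t-BuMe2SiOTf, 2,6-lutidine, −78 → 0 °C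
Reagents that add atoms: tert-butyldimethylsilyl triflate CC(C)(C)[Si](C)(C)OS(=O)(=O)C(F)(F)F
Why: Diastereoselective ketone reduction, in which the bulky hydride should approach along the equatorial trajectory anti to the adjacent C7–C11 bond and give the axial 8β-alkoxide cis to C11 (as with 2-substituted cycloalkanones), which is silylated in the same flask.

Step 12
Reactants: 23 silyl ether
Product: 24 C5 alcohol
Conditions: H2 (1 atm), Pd(OH)2/C, EtOH, rt
Reagents that add atoms: none
Why: Hydrogenolysis of the benzylic 1-phenylethyl ether removes the auxiliary and frees the C5 hydroxyl, while silyl ether, ketal and lactone are inert and no alkene is present yet.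

Step 13
Reactants: 24 C5 alcohol
Product: 28 α-methylene lactone, via dilithium alkoxide–enolate 25 (not isolated), via Mannich base 26 (not isolated), via trimethylammonium iodide 27 (not isolated)
Conditions: LiN(i-Pr)2 (2.5 equiv), THF, −78 °C; Me2N=CH2 I (Eschenmoser's salt), −78 °C → rt; then MeI, MeOH, rt; then aq. NaHCO3, CH2Cl2
Reagents that add atoms: Eschenmoser's salt C=[N+](C)C.[I-]
Why: α-Methylenation of the lactone by Mannich reaction of its enolate, quaternisation and Hofmann-type elimination should install C13; C11 becomes trigonal, so no new stereocentre remains and C7 is untouched.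

Step 14
Reactants: 28 α-methylene lactone; 29 angelic acid
Product: 31 C5 angelate, via mixed anhydride 30 (not isolated)
Conditions: 29, 2,4,6-trichlorobenzoyl chloride, Et3N, toluene, rt; then 28, toluene, 80 °C
Reagents that add atoms: none
Why: Yamaguchi esterification through the mixed anhydride should acylate the hindered C5 hydroxyl without a nucleophilic amine catalyst, conditions chosen to preserve the (Z)-geometry of the angeloyl group.

Step 15
Reactants: 31 angelate
Product: 32 C1,C2-diol
Conditions: AcOH–H2O (4:1), 40 °C
Reagents that add atoms: none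
Why: Mild acid hydrolysis of the dioxolane frees the tertiary and the primary hydroxyl, while the secondary silyl ether, the angelate and the α-methylene lactone should survive.

Step 16
Reactants: 32 diol
Product: 33 C2 aldehyde
Conditions: TEMPO (0.2 equiv), PhI(OAc)2 (1.1 equiv), CH2Cl2, rt
Reagents that add atoms: none
Why: Oxoammonium (TEMPO) oxidation is selective for the primary alcohol, the tertiary C1 hydroxyl cannot be oxidised, and with C8 silylated no lactol or lactone can form.

Step 17
Reactants: 33 aldehyde; 34 (E)-1-bromoprop-1-ene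
Product: 36 allylic alcohol (both C2 epimers), via (E)-prop-1-enylchromium dichloride 35 (not isolated)
Conditions: CrCl2 (5 equiv), NiCl2 (cat.), DMF, rt
Reagents that add atoms: none
Why: Nozaki–Hiyama–Kishi addition, in which the alkenylchromium reagent should add only to the aldehyde (esters, lactone and enoate are inert) with retention of the (E)-alkene; the C2 configuration is of no consequence because C2 is oxidised next.

Step 18
Reactants: 36 allylic alcohol
Product: 37 8-O-silyl ether of the target
Conditions: 2-iodoxybenzoic acid, DMSO, rt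
Reagents that add atoms: none
Why: Oxidation of the secondary allylic alcohol to the enone with 2-iodoxybenzoic acid, which oxidises 1,2-diols without C–C cleavage and leaves the tertiary alcohol alone.

Step 19
Reactants: 37 silyl ether
Product: 38 target CNP0206014.2
Conditions: HF·pyridine, THF, 0 °C → rt
Reagents that add atoms: none
Why: Fluoride-mediated desilylation should free the C8 hydroxyl without touching the esters, the enone or the α-methylene lactone.

**Compound list**

1 | 1,1-dimethoxypropan-2-one | CC(=O)C(OC)OC | starting material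
2 | (S)-1-phenylethanol | C[C@H](O)c1ccccc1 | starting material
3 | 1-methoxy-1-[(1S)-1-phenylethoxy]propan-2-one (both acetal epimers) | CC(=O)C(OC)O[C@@H](C)c1ccccc1 | intermediate
4 | triethyl({3-methoxy-3-[(1S)-1-phenylethoxy]prop-1-en-2-yl}oxy)silane | C=C(O[Si](CC)(CC)CC)C(OC)O[C@@H](C)c1ccccc1 | intermediate
5 | 3-methoxyfuran | COc1ccoc1 | starting material
6 | 1-[(1S)-1-phenylethoxy]-2-(triethylsilyloxy)allyl cation triflate (not isolated) | C=C(O[Si](CC)(CC)CC)C=[O+][C@@H](C)c1ccccc1.[O-]S(=O)(=O)C(F)(F)F | intermediate
7 | (1R,2S,5R)-6-methoxy-2-[(1S)-1-phenylethoxy]-8-oxabicyclo[3.2.1]oct-6-en-3-one (alkoxy equatorial) | O1[C@@H]2C=C(OC)[C@H]1CC(=O)[C@H]2O[C@@H](C)c1ccccc1 | intermediate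
8 | lithium enolate of 7 (C1=C10; not isolated) | O1[C@@H]2C=C(OC)[C@H]1C=C(O[Li])[C@H]2O[C@@H](C)c1ccccc1 | intermediate
9 | (1R,2S,4S,5R)-6-methoxy-4-methyl-2-[(1S)-1-phenylethoxy]-8-oxabicyclo[3.2.1]oct-6-en-3-one (methyl axial) | O1[C@@H]2C=C(OC)[C@H]1[C@H](C)C(=O)[C@H]2O[C@@H](C)c1ccccc1 | intermediate
10 | β-hydroxysilane: 9 with C(OH)CH2SiMe3 in place of the ketone (carbinol configuration of no consequence; not isolated) | O1[C@@H]2C=C(OC)[C@H]1[C@H](C)C(O)(C[Si](C)(C)C)[C@H]2O[C@@H](C)c1ccccc1 | intermediate
11 | 4-methyl-3-methylidene-2-[(1S)-1-phenylethoxy]-8-oxabicyclo[3.2.1]octan-6-one (ring stereocentres as in 9) | O1[C@@H]2CC(=O)[C@H]1[C@H](C)C(=C)[C@H]2O[C@@H](C)c1ccccc1 | intermediate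
12 | 3-hydroxy-3-(hydroxymethyl)-4-methyl-2-[(1S)-1-phenylethoxy]-8-oxabicyclo[3.2.1]octan-6-one (3-OH syn to the oxygen bridge) | O1[C@@H]2CC(=O)[C@H]1[C@H](C)[C@@](O)(CO)[C@H]2O[C@@H](C)c1ccccc1 | intermediate
13 | acetonide of 12 (spiro dioxolane on C1) | O1[C@@H]2CC(=O)[C@H]1[C@H](C)[C@@]3(COC(C)(C)O3)[C@H]2O[C@@H](C)c1ccccc1 | intermediate
14 | ethyl glyoxylate | CCOC(=O)C=O | starting material
15 | lithium enolate of 13 (C7=C8; not isolated) | O1[C@@H]2C=C(O[Li])[C@H]1[C@H](C)[C@@]3(COC(C)(C)O3)[C@H]2O[C@@H](C)c1ccccc1 | intermediate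
16 | lithium aldolate: 13 with CH(OLi)CO2Et on C7 (not isolated) | O1[C@@H]2C(C(O[Li])C(=O)OCC)C(=O)[C@H]1[C@H](C)[C@@]3(COC(C)(C)O3)[C@H]2O[C@@H](C)c1ccccc1 | intermediate
17 | β-mesyloxy ketone: 13 with CH(OSO2Me)CO2Et on C7 (not isolated) | O1[C@@H]2C(C(OS(C)(=O)=O)C(=O)OCC)C(=O)[C@H]1[C@H](C)[C@@]3(COC(C)(C)O3)[C@H]2O[C@@H](C)c1ccccc1 | intermediate
18 | (E)-alkylidene keto ester: 13 with C7=CH–CO2Et | O1[C@@H]2/C(=C\C(=O)OCC)C(=O)[C@H]1[C@H](C)[C@@]3(COC(C)(C)O3)[C@H]2O[C@@H](C)c1ccccc1 | intermediate
19 | keto ester: 13 with endo CH2CO2Et on C7 | O1[C@@H]2[C@@H](CC(=O)OCC)C(=O)[C@H]1[C@H](C)[C@@]3(COC(C)(C)O3)[C@H]2O[C@@H](C)c1ccccc1 | intermediate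
20 | monocyclic hydroxy keto ester (C6–OH, C8 ketone, C9 methylene; not isolated) | O[C@@H]1[C@@H](CC(=O)OCC)C(=O)C[C@H](C)[C@@]3(COC(C)(C)O3)[C@H]1O[C@@H](C)c2ccccc2 | intermediate
21 | trans-fused keto lactone (12,6-olide, C8 ketone, C5 phenylethyl ether, C1/C2 acetonide) | O=C1O[C@@H]2[C@@H](C1)C(=O)C[C@H](C)[C@@]3(COC(C)(C)O3)[C@H]2O[C@@H](C)c1ccccc1 | intermediate
22 | 8β-alcohol of 21 (present as its lithium alkoxide; not isolated) | O=C1O[C@@H]2[C@@H](C1)[C@@H](O)C[C@H](C)[C@@]3(COC(C)(C)O3)[C@H]2O[C@@H](C)c1ccccc1 | intermediate
23 | 8-O-tert-butyldimethylsilyl ether of 22 | O=C1O[C@@H]2[C@@H](C1)[C@@H](O[Si](C)(C)C(C)(C)C)C[C@H](C)[C@@]3(COC(C)(C)O3)[C@H]2O[C@@H](C)c1ccccc1 | intermediate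
24 | C5 alcohol (auxiliary removed) | O=C1O[C@@H]2[C@@H](C1)[C@@H](O[Si](C)(C)C(C)(C)C)C[C@H](C)[C@@]3(COC(C)(C)O3)[C@H]2O | intermediate
25 | dilithium alkoxide–enolate of 24 (not isolated) | [Li]OC=1O[C@@H]2[C@@H](C=1)[C@@H](O[Si](C)(C)C(C)(C)C)C[C@H](C)[C@@]3(COC(C)(C)O3)[C@H]2O[Li] | intermediate
26 | Mannich base: 24 with CH2NMe2 on C11 (not isolated) | CN(C)CC1C(=O)O[C@@H]2[C@@H]1[C@@H](O[Si](C)(C)C(C)(C)C)C[C@H](C)[C@@]3(COC(C)(C)O3)[C@H]2O | intermediate
27 | trimethylammonium iodide of 26 (not isolated) | C[N+](C)(C)CC1C(=O)O[C@@H]2[C@@H]1[C@@H](O[Si](C)(C)C(C)(C)C)C[C@H](C)[C@@]3(COC(C)(C)O3)[C@H]2O.[I-] | intermediate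
28 | α-methylene lactone with free C5 hydroxyl | C=C1C(=O)O[C@@H]2[C@@H]1[C@@H](O[Si](C)(C)C(C)(C)C)C[C@H](C)[C@@]3(COC(C)(C)O3)[C@H]2O | intermediate
29 | angelic acid ((Z)-2-methylbut-2-enoic acid) | C/C=C(/C)C(=O)O | starting material
30 | angelic 2,4,6-trichlorobenzoic anhydride (not isolated) | C/C=C(/C)C(=O)OC(=O)c1c(Cl)cc(Cl)cc1Cl | intermediate
31 | C5 angelate (8-O-silyl, C1/C2 acetonide) | C=C1C(=O)O[C@@H]2[C@@H]1[C@@H](O[Si](C)(C)C(C)(C)C)C[C@H](C)[C@@]3(COC(C)(C)O3)[C@H]2OC(=O)/C(C)=C\C | intermediate
32 | C1,C2-diol | C=C1C(=O)O[C@@H]2[C@@H]1[C@@H](O[Si](C)(C)C(C)(C)C)C[C@H](C)[C@@](O)(CO)[C@H]2OC(=O)/C(C)=C\C | intermediate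
33 | C2 aldehyde | C=C1C(=O)O[C@@H]2[C@@H]1[C@@H](O[Si](C)(C)C(C)(C)C)C[C@H](C)[C@@](O)(C=O)[C@H]2OC(=O)/C(C)=C\C | intermediate
34 | (E)-1-bromoprop-1-ene | C/C=C/Br | starting material
35 | (E)-prop-1-enylchromium dichloride (not isolated) | C/C=C/[Cr](Cl)Cl | intermediate
36 | allylic alcohol (both C2 epimers) | C=C1C(=O)O[C@@H]2[C@@H]1[C@@H](O[Si](C)(C)C(C)(C)C)C[C@H](C)[C@@](O)(C(O)/C=C/C)[C@H]2OC(=O)/C(C)=C\C | intermediate
37 | 8-O-tert-butyldimethylsilyl ether of the target | C=C1C(=O)O[C@@H]2[C@@H]1[C@@H](O[Si](C)(C)C(C)(C)C)C[C@H](C)[C@@](O)(C(=O)/C=C/C)[C@H]2OC(=O)/C(C)=C\C | intermediate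
38 | CNP0206014.2 | C=C1C(=O)O[C@@H]2[C@@H]1[C@@H](O)C[C@H](C)[C@@](O)(C(=O)/C=C/C)[C@H]2OC(=O)/C(C)=C\C | target

**Step count and risks**

Total step count: 19. Longest linear sequence: 19 steps (from 1; compounds 2, 5, 14, 29 and 34 are purchased).

Steps most likely to fail:

1. Step 3. The very electron-rich methoxyfuran may be consumed by proton loss after the first C–C bond (substitution instead of ring closure) or by acid-induced oligomerisation, and regiocontrol may erode. The fallback sets out from 4 and moves the introduction of the C8 oxygen behind the cycloaddition. The same cycloaddition through cation 6 is run with 3-bromofuran, a less donating and acid-stable diene whose C2 is still the nucleophilic position; this should give the 6-bromo cycloadduct F1. F1 is methylated as in step 4 to the axial methyl ketone F2, and Peterson methylenation as in step 5 gives the bromodiene F3. Miyaura borylation (B2pin2, PdCl2(dppf), KOAc, dioxane, 80 °C) converts the alkenyl bromide into the alkenyl pinacol boronate F4, and oxidation with NaBO3·4H2O in THF–H2O gives the C8 ketone through its enol. The fallback comes back to the route at 11.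

2. Step 11. Hydride delivery to the conformationally mobile cycloheptanone may show poor facial selectivity, and the basic hydride may trigger β-elimination of the lactone oxygen. The fallback sets out from 21 and corrects the carbinol by inversion instead of relying on kinetic control. Reduction with NaBH4 in MeOH at −40 °C (small hydride, axial-type attack) should favour the 8α-alcohol F5, and any 8β-alcohol 22 formed alongside goes on directly. Mitsunobu inversion of F5 (PPh3, diisopropyl azodicarboxylate, chloroacetic acid, toluene, 0 °C → rt) gives the 8β-chloroacetate F6. Thiourea and NaHCO3 in EtOH remove the chloroacetyl group without opening the lactone. The fallback comes back to the route at 22, which is silylated with t-BuMe2SiOTf and 2,6-lutidine to 23.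

3. Step 14. Acylation of the hindered C5 hydroxyl next to the quaternary C1 may be slow, and forcing conditions may isomerise the (Z)-angeloyl unit to the (E)-isomer. The fallback sets out from 28 and builds the (Z)-alkene on the ester instead of transferring it. Esterification with the saturated, less hindered 2-[bis(2,2,2-trifluoroethoxy)phosphoryl]propanoic acid (diisopropylcarbodiimide, DMAP, CH2Cl2) gives the phosphonopropanoate F7. Still–Gennari olefination of F7 with acetaldehyde (KN(SiMe3)2, 18-crown-6, THF, −78 °C) should give the (Z)-2-methylbut-2-enoate. The fallback comes back to the route at 31.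

Further compounds
F1 | step 3 | 6-bromo-2-[(1S)-1-phenylethoxy]-8-oxabicyclo[3.2.1]oct-6-en-3-one (alkoxy equatorial) | O1[C@@H]2C=C(Br)[C@H]1CC(=O)[C@H]2O[C@@H](C)c1ccccc1
F2 | step 3 | 6-bromo-4-methyl-2-[(1S)-1-phenylethoxy]-8-oxabicyclo[3.2.1]oct-6-en-3-one (methyl axial) | O1[C@@H]2C=C(Br)[C@H]1[C@H](C)C(=O)[C@H]2O[C@@H](C)c1ccccc1
F3 | step 3 | 6-bromo-4-methyl-3-methylidene-2-[(1S)-1-phenylethoxy]-8-oxabicyclo[3.2.1]oct-6-ene | O1[C@@H]2C=C(Br)[C@H]1[C@H](C)C(=C)[C@H]2O[C@@H](C)c1ccccc1
F4 | step 3 | alkenyl pinacol boronate (F3 with Bpin in place of Br) | O1[C@@H]2C=C(B3OC(C)(C)C(C)(C)O3)[C@H]1[C@H](C)C(=C)[C@H]2O[C@@H](C)c1ccccc1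
F5 | step 11 | 8α-alcohol (C8 epimer of 22) | O=C1O[C@@H]2[C@@H](C1)[C@H](O)C[C@H](C)[C@@]3(COC(C)(C)O3)[C@H]2O[C@@H](C)c1ccccc1
F6 | step 11 | 8β-chloroacetate of 22 | O=C1O[C@@H]2[C@@H](C1)[C@@H](OC(=O)CCl)C[C@H](C)[C@@]3(COC(C)(C)O3)[C@H]2O[C@@H](C)c1ccccc1
F7 | step 14 | C5 2-[bis(2,2,2-trifluoroethoxy)phosphoryl]propanoate of 28 | C=C1C(=O)O[C@@H]2[C@@H]1[C@@H](O[Si](C)(C)C(C)(C)C)C[C@H](C)[C@@]3(COC(C)(C)O3)[C@H]2OC(=O)C(C)P(=O)(OCC(F)(F)F)OCC(F)(F)F
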